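**Retrosynthetic overview**
1. Target 15 ⇐ its acetate 14, by ester methanolysis that does not touch the carbinol C–O bond.
2. 14 ⇐ tetrabromo γ-keto acid 12, by enol-lactonisation and loss of HBr; 12 ⇐ 2-substituted levulinic acid 11 by exhaustive α-bromination.
3. 11 ⇐ syn-aldol adduct 7 (auxiliary to benzyl ester, O-acetylation, Wacker oxidation of the allyl group, hydrogenolysis).
4. 7 ⇐ butanal + N-pent-4-enoyl oxazolidinone 3: an Evans boron aldol forms the C3–C1′ bond and sets the (R)-carbinol centre.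
5. Ring order: the chain stays acyclic until step 8; the furanone is the only ring.

Assumption: simple reagents that deliver a protecting group or a heteroatom (benzyl alcohol, acetic anhydride, bromine, water) are named under "Reagents that add atoms" and are not numbered.

The endgame (steps 7–9) is designed by analogy to the known ring closure of brominated 2-alkyl-levulinic acids to fimbrolides; it has no direct precedent with the 1′-acetoxy group in place.

**Step 1**
Reactants: 1 (4S)-4-benzyl-1,3-oxazolidin-2-one; 2 pent-4-enoyl chloride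
Product: 3 (4S)-4-benzyl-3-(pent-4-enoyl)-1,3-oxazolidin-2-one
Conditions: Et3N, DMAP (cat.), CH2Cl2, 0 °C → rt
Reagents that add atoms: none
Why: DMAP-catalysed N-acylation (nucleophilic acyl substitution) of the oxazolidinone by the acid chloride, with no stereocentre touched.

**Step 2**
Reactants: 3 (4S)-4-benzyl-3-(pent-4-enoyl)-1,3-oxazolidin-2-one; 4 butanal
Product: 7 (4S)-4-benzyl-3-[(2S,3R)-3-hydroxy-2-(prop-2-en-1-yl)hexanoyl]-1,3-oxazolidin-2-one, via Z-boron enolate 5 (not isolated), via boron aldolate 6 (not isolated)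
Conditions: Bu2BOTf, i-Pr2NEt, CH2Cl2, −78 → 0 °C; butanal, −78 → 0 °C; then pH 7 buffer, MeOH, 30% H2O2, 0 °C
Reagents that add atoms: none
Why: Evans syn aldol: the Z-boron enolate reacts through a Zimmerman–Traxler chair on the face opposite the benzyl group of the (S)-auxiliary, giving the (2S,3R) adduct whose C3 is the (R)-carbinol centre of the target (C2 is flattened later).

**Step 3**
Reactants: 7 (4S)-4-benzyl-3-[(2S,3R)-3-hydroxy-2-(prop-2-en-1-yl)hexanoyl]-1,3-oxazolidin-2-one
Product: 8 benzyl (2S,3R)-3-hydroxy-2-(prop-2-en-1-yl)hexanoate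
Conditions: BnOH, n-BuLi, THF, −78 → 0 °C; then 1 M HCl
Reagents that add atoms: benzyl alcohol, OCc1ccccc1
Why: Transesterification of the imide by lithium benzyloxide at the exocyclic carbonyl releases the auxiliary and gives an ester that can later be cleaved by hydrogenolysis without touching an acetate; the carbinol centre is not involved.

**Step 4**
Reactants: 8 benzyl (2S,3R)-3-hydroxy-2-(prop-2-en-1-yl)hexanoate
Product: 9 benzyl (2S,3R)-3-(acetyloxy)-2-(prop-2-en-1-yl)hexanoate
Conditions: Ac2O, pyridine, DMAP (cat.), CH2Cl2, 0 °C → rt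
Reagents that add atoms: acetic anhydride, CC(=O)OC(C)=O
Why: DMAP-catalysed O-acetylation with retention (C–O bond not broken); the acetate stops the alcohol from closing onto the later γ-ketone and survives Br2/HBr and P2O5.

**Step 5**
Reactants: 9 benzyl (2S,3R)-3-(acetyloxy)-2-(prop-2-en-1-yl)hexanoate
Product: 10 benzyl (2S,3R)-3-(acetyloxy)-2-(2-oxopropyl)hexanoate
Conditions: PdCl2 (10 mol %), CuCl, O2 (1 atm), DMF/H2O (7:1), rt
Reagents that add atoms: water, O
Why: Tsuji–Wacker oxidation: Markovnikov hydroxypalladation of the terminal alkene gives the methyl ketone, i.e. the levulinate skeleton, under near-neutral conditions.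

**Step 6**
Reactants: 10 benzyl (2S,3R)-3-(acetyloxy)-2-(2-oxopropyl)hexanoate
Product: 11 (2S,3R)-3-(acetyloxy)-2-(2-oxopropyl)hexanoic acid
Conditions: H2 (1 atm), 10% Pd/C, EtOAc, rt
Reagents that add atoms: none
Why: Hydrogenolysis of the benzyl ester frees the acid under neutral conditions that leave the ketone, the acetate and both stereocentres alone.

**Step 7**
Reactants: 11 (2S,3R)-3-(acetyloxy)-2-(2-oxopropyl)hexanoic acid
Product: 12 (2S)-2-[(1R)-1-(acetyloxy)butyl]-3,3,5,5-tetrabromo-4-oxopentanoic acid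
Conditions: Br2 (4.2 equiv), HBr (33% in AcOH, cat.), CHCl3, 0 → 45 °C, dark
Reagents that add atoms: bromine, BrBr
Why: Acid-catalysed α-bromination of the ketone through its enols; HBr-mediated equilibration is expected to spread four bromines over both α-carbons as in acetone → 1,1,3,3-tetrabromoacetone, while the C–H next to CO2H and the acetoxy carbinol do not react.

**Step 8**
Reactants: 12 (2S)-2-[(1R)-1-(acetyloxy)butyl]-3,3,5,5-tetrabromo-4-oxopentanoic acid
Product: 14 (1R)-1-[4-bromo-5-(dibromomethylidene)-2-oxo-2,5-dihydrofuran-3-yl]butyl acetate, via tetrabromo enol lactone 13 (not isolated)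
Conditions: P2O5, CH2Cl2, reflux; then Et3N (1.1 equiv), CH2Cl2, 0 °C
Reagents that add atoms: none
Why: Cyclodehydration of the γ-keto acid through its lactol to the enol lactone (the ring closure used for brominated 2-alkyl-levulinic acids), then E1cB loss of HBr across C3–C4, where the allylic bromide leaves far faster than the acetate; the CBr2 terminus has no E/Z issue.

**Step 9**
Reactants: 14 (1R)-1-[4-bromo-5-(dibromomethylidene)-2-oxo-2,5-dihydrofuran-3-yl]butyl acetate
Product: 15 4-bromo-5-(dibromomethylidene)-3-[(1R)-1-hydroxybutyl]furan-2(5H)-one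
Conditions: HCl (1.25 M in MeOH), 0 °C → rt
Reagents that add atoms: none
Why: Acid-catalysed transesterification (acyl–oxygen cleavage) removes the acetate with retention at the carbinol; the conjugated bromo enol lactone is the kind of ring that is made in strong acid and should tolerate it.

**Compound list**
1 | (4S)-4-benzyl-1,3-oxazolidin-2-one | O=C1N[C@@H](Cc2ccccc2)CO1 | starting material
2 | pent-4-enoyl chloride | C=CCCC(Cl)=O | starting material
3 | (4S)-4-benzyl-3-(pent-4-enoyl)-1,3-oxazolidin-2-one | C=CCCC(=O)N1[C@@H](Cc2ccccc2)COC1=O | intermediate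
4 | butanal | CCCC=O | starting material
5 | (4S)-4-benzyl-3-[(1Z)-1-[(dibutylboranyl)oxy]penta-1,4-dien-1-yl]-1,3-oxazolidin-2-one (Z-boron enolate) | C=CC/C=C(\OB(CCCC)CCCC)N1[C@@H](Cc2ccccc2)COC1=O | intermediate
6 | (4S)-4-benzyl-3-[(2S,3R)-3-[(dibutylboranyl)oxy]-2-(prop-2-en-1-yl)hexanoyl]-1,3-oxazolidin-2-one (boron aldolate) | CCC[C@@H](OB(CCCC)CCCC)[C@H](CC=C)C(=O)N1[C@@H](Cc2ccccc2)COC1=O | intermediate
7 | (4S)-4-benzyl-3-[(2S,3R)-3-hydroxy-2-(prop-2-en-1-yl)hexanoyl]-1,3-oxazolidin-2-one | CCC[C@@H](O)[C@H](CC=C)C(=O)N1[C@@H](Cc2ccccc2)COC1=O | intermediate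
8 | benzyl (2S,3R)-3-hydroxy-2-(prop-2-en-1-yl)hexanoate | CCC[C@@H](O)[C@H](CC=C)C(=O)OCc1ccccc1 | intermediate
9 | benzyl (2S,3R)-3-(acetyloxy)-2-(prop-2-en-1-yl)hexanoate | CCC[C@@H](OC(C)=O)[C@H](CC=C)C(=O)OCc1ccccc1 | intermediate
10 | benzyl (2S,3R)-3-(acetyloxy)-2-(2-oxopropyl)hexanoate | CCC[C@@H](OC(C)=O)[C@H](CC(C)=O)C(=O)OCc1ccccc1 | intermediate
11 | (2S,3R)-3-(acetyloxy)-2-(2-oxopropyl)hexanoic acid | CCC[C@@H](OC(C)=O)[C@H](CC(C)=O)C(O)=O | intermediate
12 | (2S)-2-[(1R)-1-(acetyloxy)butyl]-3,3,5,5-tetrabromo-4-oxopentanoic acid | CCC[C@@H](OC(C)=O)[C@H](C(Br)(Br)C(=O)C(Br)Br)C(O)=O | intermediate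
13 | (1R)-1-[(3S)-4,4-dibromo-5-(dibromomethylidene)-2-oxooxolan-3-yl]butyl acetate | CCC[C@@H](OC(C)=O)[C@H]1C(=O)OC(=C(Br)Br)C1(Br)Br | intermediate
14 | (1R)-1-[4-bromo-5-(dibromomethylidene)-2-oxo-2,5-dihydrofuran-3-yl]butyl acetate | CCC[C@@H](OC(C)=O)C1=C(Br)C(=C(Br)Br)OC1=O | intermediate
15 | 4-bromo-5-(dibromomethylidene)-3-[(1R)-1-hydroxybutyl]furan-2(5H)-one | CCC[C@@H](O)C1=C(Br)C(=C(Br)Br)OC1=O | target

**Total step count:** 9. **Longest linear sequence:** 9 steps (1 + 2 → 15).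

**Steps most likely to fail**

Step 7 (exhaustive bromination). The risk is a mixture of tri-, tetra- and pentabromides, mainly at the terminal carbon. The fallback sets out from 11 and comes back at 14. Brominate 11 with only 3.0 equiv Br2 (cat. HBr, CHCl3, rt) to (2S)-2-[(1R)-1-(acetyloxy)butyl]-3,3,5-tribromo-4-oxopentanoic acid F1. This only helps if the C3 gem-dibromide forms before the second terminal bromine, which must be checked by NMR. Close the ring with P2O5 in CH2Cl2 to (1R)-1-[(3S,5Z)-4,4-dibromo-5-(bromomethylidene)-2-oxooxolan-3-yl]butyl acetate F2 (not isolated). Eliminate HBr with Et3N to (1R)-1-[(5Z)-4-bromo-5-(bromomethylidene)-2-oxo-2,5-dihydrofuran-3-yl]butyl acetate F3. The last bromine then goes onto the ring system instead of the open chain: Br2 (CH2Cl2, 0 °C → rt) adds across the exocyclic double bond to give (1R)-1-[4,5-dibromo-5-(dibromomethyl)-2-oxo-2,5-dihydrofuran-3-yl]butyl acetate F4 (both C5 epimers), and Et3N at 0 °C eliminates HBr from it to rejoin the route at 14.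

Step 8 (P2O5 ring closure). The risk is that the hindered, electron-poor ketone does not dehydrate cleanly or that the acetate suffers. The fallback sets out from 12 and comes back at 13. Instead of dehydrating the lactol with acid, activate the carboxyl: (COCl)2 with cat. DMF in CH2Cl2 gives (2S)-2-[(1R)-1-(acetyloxy)butyl]-3,3,5,5-tetrabromo-4-oxopentanoyl chloride F5. Et3N (2.2 equiv, −20 → 0 °C) then drives intramolecular O-acylation of the readily formed dibromomethyl-ketone enolate to the enol lactone 13, and the second equivalent of base removes HBr as in step 8.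

Step 9 (deacetylation). The risk is slow methanolysis of a hindered secondary acetate next to an electrophilic enol lactone. The fallback sets out from 8 and comes back at 15, carrying the alcohol as a methoxyacetate, which is cleaved by neutral, chelation-assisted methanolysis. Acylate 8 with methoxyacetyl chloride (pyridine, cat. DMAP) to benzyl (2S,3R)-3-[(methoxyacetyl)oxy]-2-(prop-2-en-1-yl)hexanoate F6. Wacker oxidation as in step 5 gives benzyl (2S,3R)-3-[(methoxyacetyl)oxy]-2-(2-oxopropyl)hexanoate F7. Hydrogenolysis as in step 6 gives (2S,3R)-3-[(methoxyacetyl)oxy]-2-(2-oxopropyl)hexanoic acid F8. Bromination as in step 7 gives (2S)-3,3,5,5-tetrabromo-2-[(1R)-1-[(methoxyacetyl)oxy]butyl]-4-oxopentanoic acid F9. P2O5 closes the ring to (1R)-1-[(3S)-4,4-dibromo-5-(dibromomethylidene)-2-oxooxolan-3-yl]butyl methoxyacetate F10 (not isolated), and Et3N gives (1R)-1-[4-bromo-5-(dibromomethylidene)-2-oxo-2,5-dihydrofuran-3-yl]butyl methoxyacetate F11. Yb(OTf)3 (20 mol %) in MeOH at rt then releases 15.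

**Further compounds**
F1 | step 7 | (2S)-2-[(1R)-1-(acetyloxy)butyl]-3,3,5-tribromo-4-oxopentanoic acid | CCC[C@@H](OC(C)=O)[C@H](C(Br)(Br)C(=O)CBr)C(O)=O
F2 | step 7 | (1R)-1-[(3S,5Z)-4,4-dibromo-5-(bromomethylidene)-2-oxooxolan-3-yl]butyl acetate | CCC[C@@H](OC(C)=O)[C@H]1C(=O)O/C(=C\Br)C1(Br)Br
F3 | step 7 | (1R)-1-[(5Z)-4-bromo-5-(bromomethylidene)-2-oxo-2,5-dihydrofuran-3-yl]butyl acetate | CCC[C@@H](OC(C)=O)C1=C(Br)/C(=C/Br)OC1=O
F4 | step 7 | (1R)-1-[4,5-dibromo-5-(dibromomethyl)-2-oxo-2,5-dihydrofuran-3-yl]butyl acetate (both C5 epimers) | CCC[C@@H](OC(C)=O)C1=C(Br)C(Br)(C(Br)Br)OC1=O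
F5 | step 8 | (2S)-2-[(1R)-1-(acetyloxy)butyl]-3,3,5,5-tetrabromo-4-oxopentanoyl chloride | CCC[C@@H](OC(C)=O)[C@H](C(Br)(Br)C(=O)C(Br)Br)C(Cl)=O
F6 | step 9 | benzyl (2S,3R)-3-[(methoxyacetyl)oxy]-2-(prop-2-en-1-yl)hexanoate | CCC[C@@H](OC(=O)COC)[C@H](CC=C)C(=O)OCc1ccccc1
F7 | step 9 | benzyl (2S,3R)-3-[(methoxyacetyl)oxy]-2-(2-oxopropyl)hexanoate | CCC[C@@H](OC(=O)COC)[C@H](CC(C)=O)C(=O)OCc1ccccc1
F8 | step 9 | (2S,3R)-3-[(methoxyacetyl)oxy]-2-(2-oxopropyl)hexanoic acid | CCC[C@@H](OC(=O)COC)[C@H](CC(C)=O)C(O)=O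
F9 | step 9 | (2S)-3,3,5,5-tetrabromo-2-[(1R)-1-[(methoxyacetyl)oxy]butyl]-4-oxopentanoic acid | CCC[C@@H](OC(=O)COC)[C@H](C(Br)(Br)C(=O)C(Br)Br)C(O)=O
F10 | step 9 | (1R)-1-[(3S)-4,4-dibromo-5-(dibromomethylidene)-2-oxooxolan-3-yl]butyl methoxyacetate | CCC[C@@H](OC(=O)COC)[C@H]1C(=O)OC(=C(Br)Br)C1(Br)Br
F11 | step 9 | (1R)-1-[4-bromo-5-(dibromomethylidene)-2-oxo-2,5-dihydrofuran-3-yl]butyl methoxyacetate | CCC[C@@H](OC(=O)COC)C1=C(Br)C(=C(Br)Br)OC1=O
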